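Remark on the chemistry: the target has no stereocentre, so no stereodescriptors are needed, and chloromethyl methyl ether, a carcinogenic alkylating agent, is assumed to be used as a commercial solution under closed handling.

## Structural features

The target is one benzene ring with six substituents, no second ring, no side chain longer than a methyl group and no stereocentre, so ring fusion and neighbouring stereocentres do not arise. Numbered from the methyl carbon, the ring bears CH3 at C1, Br at C2, OH at C3, OH at C4, Br at C5 and Br at C6, which makes the compound 3,4,6-tribromo-5-methylbenzene-1,2-diol, the fully brominated 4-methylcatechol. The free catechol is the fragile group, because base and oxidants convert it into the ortho-quinone. The three aryl bromides rule out reducing conditions and unselective organometallic reagents, and the methyl group flanked by two bromines is open to side-chain bromination. The carbon skeleton is trivial, and the real difficulty is regiochemical, namely placing two oxygens and three bromines on a toluene ring without ambiguity. The C4 oxygen stands para to the C1 methyl group, and with bromine at C3 in place of oxygen the ring would be 2,3,5,6-tetrabromo-4-methylphenol, which has a mirror plane through C1 and C4 and therefore equivalent bromines at C3 and C5. The key step exploits this feature: the C3–Br bond next to the C4 oxygen is converted into the C3–O bond by way of C3–Mg and C3–B, and the C4 oxygen, masked as a chelating acetal, chooses the site.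

## Logic of the disconnections

Working backwards from 9, the C4 hydroxyl is masked again as a methoxymethyl acetal, so the bond concerned is the aryl-O–CH2 bond of 8. The cut is placed here because 9 is the most oxidation-prone compound of the sequence and should appear only at the end, and because this acetal is the group that steers the preceding step. No skeletal simplification results, but the two oxygens become distinguishable. The forward step must cleave the acetal with acid and leave the three C–Br bonds untouched.

The C3–O bond of 8 is cut and traced back through the C3–B bond of 7 and the C3–Mg bond of 6 to the C3–Br bond of 4, with 5 as the source of boron. The C3 oxygen is the one substituent that exhaustive bromination of 1 cannot deliver. Exchanging it for bromine gives 4, which has a mirror plane through C1 and C4, so the two bromines beside the acetal are equivalent. The gain is a symmetric tetrabromide that needs no earlier positional decision. The forward step must exchange a bromine next to the acetal and not one next to the methyl group, must stop after one exchange, must keep 6 from losing magnesium halide to an aryne, and must oxidise 7 before it is protodeboronated.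

The aryl-O–CH2 bond of 4 is cut to give 2 and 3. A free hydroxyl would destroy one equivalent of the exchange reagent and leave a phenoxide too electron-rich for clean exchange. The acetal offers two oxygens that can hold magnesium and is the smallest chelating group that fits between two ortho bromines. The gain is the unprotected 2. The forward step has to alkylate a hindered, weakly nucleophilic phenoxide on oxygen.

All four C–Br bonds of 2 are cut, which leads to 1. Each free ring position of 1 takes the same substituent, so no regiocontrol is needed and the starting material is a bulk chemical. The forward step must force bromine into the two positions meta to the hydroxyl, which are deactivated once the first two bromines are in place, and must spare the methyl group.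

## Other disconnections considered

Alternative 1: The cut is the C3–C4 bond between the two oxygen-bearing carbons, which opens the ring to an acyclic diester. The forward key step is an acyloin condensation of dimethyl 3-methyladipate A1 with Na in hot toluene in the presence of chlorotrimethylsilane A2, which traps the enediolate and should give racemic 4-methyl-1,2-bis(trimethylsilyloxy)cyclohex-1-ene A3. Oxidative desilylation of A3 would lead to 4-methylcyclohexane-1,2-dione A4, and an excess of an electrophilic brominating agent would then have to aromatise A4 by repeated α-bromination and dehydrobromination and also fill the three remaining ring positions to reach 9. In its favour, six-membered acyloin closure is a favourable case of the reaction, the 1,2-dioxygen pattern and its relation to the methyl group are fixed when the ring forms, and no protecting group is needed. Against it, a benzene ring is built from the chain of A1 although aromatic C7 feedstocks with the right pattern are cheap, a stereocentre is created at the methyl-bearing carbon of A3 only to be destroyed, and four hydrogens must be removed from A4 by a cascade whose order cannot be steered, with a risk of bromination at sp3 carbons or at the methyl group; molten Na adds a handling hazard. In comparison, this plan is the equal of the chosen one in the certainty of the substitution pattern and, on paper, the better in step count (two or three operations from A1). It is the weaker mechanistically, because the chosen plan rests on one defined organometallic event and this one on an ill-defined oxidation–bromination cascade.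

Alternative 2: The cuts are C1–C2 and C2–C3, so that C2 leaves as a one-carbon unit and the ring contracts to a cyclopentane. Maple lactone A5 would first be converted into its silyl enol ether monoketal, 7-methyl-6-(trimethylsilyloxy)-1,4-dioxaspiro[4.4]non-6-ene A6. In the forward key step the dihalocarbene generated from bromoform A7 and a hindered alkoxide base adds to the enol ether double bond of A6, and the dibromocyclopropane opens in the cyclopropyl-to-allyl manner with loss of bromide and of the silyl group to give 2-bromo-3-methylcyclohex-2-ene-1,6-dione 6-(ethylene ketal) A8. Acid would unmask the second carbonyl group of A8, and the resulting enedione is a tautomer of 3-bromo-4-methylbenzene-1,2-diol A9, whose bromination at its two free positions would give 9. In its favour, the aromatisation is redox-neutral, which is better than any route that needs an oxidant for that purpose, the C1 methyl, C2 bromine, C3 oxygen and C4 oxygen are placed by construction, and A5 is cheap. Against it, the precise placement of the C2 bromine through A7 is wasted, because C5 and C6 of A9 still need electrophilic bromination, which would fill C2 just as readily. Making A6 means ketalising a hindered, enolised dione while keeping an acid-labile silyl enol ether, and the carbene must add to a tetrasubstituted alkene next to a spiro centre. In comparison, this plan is the equal of the chosen one in structural certainty and the better in not having to distinguish between four bromines. It is the poorer in step count (about five operations from A5 against four) and in the number of hindered, sensitive intermediates on the way to A8.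

Alternative 3: The cuts are C1–C2 and C5–C6 in a [4+2] sense, so that a four-carbon piece carries C2 to C5 with both oxygens and two bromines and a two-carbon piece carries C1 with its methyl group and C6 with its bromine. In the forward key step 2,5-dibromo-3,4-dimethoxythiophene 1,1-dioxide A10 adds 1-bromopropyne A11 across its diene termini, and the bridged adduct loses its sulfonyl bridge as a gas and aromatises to 1,2,4-tribromo-5,6-dimethoxy-3-methylbenzene A12. Cleavage of both methyl ethers of A12 with a boron trihalide would give 9. In its favour, the plan is convergent and sets all six substituents in one operation, the diene A10 is symmetric so that either orientation of A11 gives the same arene, and the aromatisation is driven by loss of the gas. Against it, A10 is not a catalogue compound and would have to come from 3,4-dimethoxythiophene A13 by dibromination and a forcing S-oxidation, thiophene dioxides tend to dimerise, and alkynes are sluggish dienophiles towards such dienes and need heat, while A11 is volatile and, as a haloalkyne, thermally hazardous. In comparison, this plan is the equal of the chosen one in regiochemical certainty and the better in convergence and in avoiding any choice between bromines. The overall count (four operations from A13 to 9 by way of A12) is about equal. The chosen plan is judged more dependable because its reagents are ordinary and its one delicate step has close analogy.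

Key step: step 3

## Route

Step 1
Reactants: 1 p-cresol (4-methylphenol)
Product: 2 2,3,5,6-tetrabromo-4-methylphenol
Conditions: Br2 (excess, neat), AlBr3 (0.2 equiv), 0 °C → rt, dark; then aq. NaHSO3
Reagents that add atoms: bromine, BrBr
Why: Lewis-acid-assisted exhaustive electrophilic aromatic bromination: the hydroxyl directs the first two bromines ortho to itself and AlBr3-polarised bromine then fills the two remaining positions next to the methyl group; all four free positions are brominated, so no regiocontrol is needed, and darkness and the ionic medium should suppress attack on the methyl group.

Step 2
Reactants: 2 2,3,5,6-tetrabromo-4-methylphenol; 3 chloromethyl methyl ether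
Product: 4 1,2,4,5-tetrabromo-3-(methoxymethoxy)-6-methylbenzene
Conditions: NaH, THF, 0 °C; then 3, 0 °C → rt
Reagents that add atoms: chloromethyl methyl ether (3), COCCl
Why: Williamson-type O-alkylation of a phenoxide by an α-chloro ether: the di-ortho-brominated phenol is acidic and is fully deprotonated by NaH, and the small, very electrophilic chloromethyl ether should still reach the hindered oxygen; C-alkylation cannot compete because every ring carbon is substituted.

Step 3
Reactants: 4 1,2,4,5-tetrabromo-3-(methoxymethoxy)-6-methylbenzene; 5 trimethyl borate
Product: 8 3,4,6-tribromo-2-(methoxymethoxy)-5-methylphenol, via arylmagnesium chloride 6 (not isolated), via dimethyl arylboronate 7 (not isolated)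
Conditions: iPrMgCl·LiCl (1.05 equiv), THF, −40 °C; 5, −40 → 0 °C; AcOH, 30% aq. H2O2, 0 °C → rt; aq. Na2S2O3
Reagents that add atoms: hydrogen peroxide, OO (oxygen of the new hydroxyl of 8); isopropylmagnesium chloride–lithium chloride, CC(C)[Mg]Cl.[Li+].[Cl-] (MgCl of 6 only); trimethyl borate (5), COB(OC)OC (B(OMe)2 of 7 only)
Why: The step joins a directed halogen–magnesium exchange on a polybromoarene to the classical Grignard-to-boronate-to-phenol sequence, both of which are known reaction types. The isopropyl group attacks bromine through a bromine ate-type transition state, and the exchange runs towards the less basic aryl carbanion, which in 4 is the carbon between the acetal oxygen and a bromine, where two ortho electron-withdrawing atoms stabilise the C–Mg bond. The two acetal oxygens pre-coordinate magnesium and so deliver the reagent to a bromine beside the ether and not beside the methyl group, and because the two candidate bromines are related by the mirror plane through the methyl and ether carbons, either one gives 6. A second exchange is not expected, because 6 is already an electron-rich arylmagnesium and only about one equivalent of reagent is present. Keeping 6 at or below −40 °C until the borate is added should prevent loss of magnesium halide to an aryne, the main decomposition path of an ortho-bromoarylmagnesium. Transmetalation gives a methoxyborate that collapses to 7, hydroperoxide then adds to boron, the aryl group migrates from boron to oxygen with the ring position unchanged, and hydrolysis frees the phenol 8. Acetic acid keeps the medium on the acid side, so that the hindered, electron-poor 7 is oxidised before base-induced protodeboronation can compete, and the acetal should survive this short exposure to weak acid. No ring is closed and no stereocentre is formed.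

Step 4
Reactants: 8 3,4,6-tribromo-2-(methoxymethoxy)-5-methylphenol
Product: 9 3,4,6-tribromo-5-methylbenzene-1,2-diol
Conditions: HCl (3 M), MeOH, rt → 40 °C
Reagents that add atoms: none
Why: Acid-catalysed acetal cleavage by transacetalisation to the solvent: the electron-poor aryloxy group is a good leaving group and the methoxymethyl cation is captured by methanol; aryl C–Br bonds and the methyl group are inert to methanolic HCl, and the catechol is not oxidised under acidic, non-oxidising conditions.

## Compound list

1 | p-cresol (4-methylphenol) | Cc1ccc(O)cc1 | starting material
2 | 2,3,5,6-tetrabromo-4-methylphenol | Cc1c(Br)c(Br)c(O)c(Br)c1Br | intermediate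
3 | chloromethyl methyl ether | COCCl | starting material
4 | 1,2,4,5-tetrabromo-3-(methoxymethoxy)-6-methylbenzene | COCOc1c(Br)c(Br)c(C)c(Br)c1Br | intermediate
5 | trimethyl borate | COB(OC)OC | starting material
6 | [3,4,6-tribromo-2-(methoxymethoxy)-5-methylphenyl]magnesium chloride (LiCl complex, not isolated) | COCOc1c([Mg]Cl)c(Br)c(C)c(Br)c1Br | intermediate
7 | dimethyl [3,4,6-tribromo-2-(methoxymethoxy)-5-methylphenyl]boronate (not isolated) | COCOc1c(B(OC)OC)c(Br)c(C)c(Br)c1Br | intermediate
8 | 3,4,6-tribromo-2-(methoxymethoxy)-5-methylphenol | COCOc1c(O)c(Br)c(C)c(Br)c1Br | intermediate
9 | 3,4,6-tribromo-5-methylbenzene-1,2-diol | Cc1c(Br)c(O)c(O)c(Br)c1Br | target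

## Step count and least certain steps

Total step count: 4. Longest linear sequence: 4 steps (1 → 2 → 4 → 8 → 9).

Step 3 (key step). The exchange may lose site selectivity, either by attack at a bromine beside the methyl group or by a second exchange. If the mixture warms before the borate is added, 6 may eliminate magnesium halide to an aryne. The hindered 7 may also be protodeboronated during the oxidation. The fallback sets out from 1 and comes back to the route at 9, and it introduces the second oxygen before any bromine. Magnesium-mediated ortho-formylation of 1 (MgCl2, Et3N, paraformaldehyde, MeCN, reflux) should give 2-hydroxy-5-methylbenzaldehyde F1. Dakin oxidation (H2O2, aq. NaOH, rt) would exchange the formyl group for a hydroxyl and give 4-methylbenzene-1,2-diol F2. Exhaustive bromination (Br2, AcOH, 0 °C → rt, then aq. NaHSO3 to reduce any ortho-quinone) should fill the three free positions and give 9 without a protecting group.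

Step 1. Bromination of the two deactivated positions meta to the hydroxyl may stay incomplete, and forcing conditions may bring bromination at the methyl group or ipso attack at the methyl-bearing carbon. The fallback sets out from 1 and comes back to the route at 8, and it postpones the two bromines beside the methyl group until the ring is activated again. Bromination of 1 with two equivalents of Br2 (AcOH, 0 °C) should give 2,6-dibromo-4-methylphenol F3. Protection as in step 2 would give 1,3-dibromo-2-(methoxymethoxy)-5-methylbenzene F4. Bromine–lithium exchange of one of its two equivalent bromines (n-BuLi, THF, −78 °C), then 5 and AcOH/H2O2 as in step 3, should give 3-bromo-2-(methoxymethoxy)-5-methylphenol F5. The two free ring positions of this phenol are ortho and para to the new hydroxyl, so N-bromosuccinimide (2 equiv, MeCN, 0 °C) should brominate both and give 8.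

Step 2. O-Alkylation of the hindered, weakly nucleophilic phenoxide may be slow or incomplete, with hydrolytic loss of the moisture-sensitive and hazardous chloromethyl ether. The fallback sets out from 2 and comes back to the route at 9, and it changes the directing group to a methyl ether. Methylation of 2 (MeI, K2CO3, DMF, rt) should give 1,2,4,5-tetrabromo-3-methoxy-6-methylbenzene F6. The exchange, borylation and oxidation of step 3, applied to this ether, in which the methoxy oxygen directs mainly by induction, would give 3,4,6-tribromo-2-methoxy-5-methylphenol F7. Demethylation with BBr3 (CH2Cl2, −78 °C → rt) should then give 9.

## Further compounds

F1 | step 3 | 2-hydroxy-5-methylbenzaldehyde | Cc1ccc(O)c(C=O)c1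
F2 | step 3 | 4-methylbenzene-1,2-diol | Cc1ccc(O)c(O)c1
F3 | step 1 | 2,6-dibromo-4-methylphenol | Cc1cc(Br)c(O)c(Br)c1
F4 | step 1 | 1,3-dibromo-2-(methoxymethoxy)-5-methylbenzene | COCOc1c(Br)cc(C)cc1Br
F5 | step 1 | 3-bromo-2-(methoxymethoxy)-5-methylphenol | COCOc1c(O)cc(C)cc1Br
F6 | step 2 | 1,2,4,5-tetrabromo-3-methoxy-6-methylbenzene | COc1c(Br)c(Br)c(C)c(Br)c1Br
F7 | step 2 | 3,4,6-tribromo-2-methoxy-5-methylphenol | COc1c(O)c(Br)c(C)c(Br)c1Br
A1 | alternative 1 | dimethyl 3-methyladipate (racemic) | COC(=O)CC(C)CCC(=O)OC
A2 | alternative 1 | chlorotrimethylsilane | C[Si](C)(C)Cl
A3 | alternative 1 | 4-methyl-1,2-bis(trimethylsilyloxy)cyclohex-1-ene (racemic) | CC1CCC(O[Si](C)(C)C)=C(O[Si](C)(C)C)C1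
A4 | alternative 1 | 4-methylcyclohexane-1,2-dione (racemic) | CC1CCC(=O)C(=O)C1
A5 | alternative 2 | maple lactone (2-hydroxy-3-methylcyclopent-2-en-1-one) | CC1=C(O)C(=O)CC1
A6 | alternative 2 | 7-methyl-6-(trimethylsilyloxy)-1,4-dioxaspiro[4.4]non-6-ene | CC1=C(O[Si](C)(C)C)C2(CC1)OCCO2
A7 | alternative 2 | bromoform | BrC(Br)Br
A8 | alternative 2 | 2-bromo-3-methylcyclohex-2-ene-1,6-dione 6-(ethylene ketal) (7-bromo-8-methyl-1,4-dioxaspiro[4.5]dec-7-en-6-one) | CC1=C(Br)C(=O)C2(CC1)OCCO2
A9 | alternative 2 | 3-bromo-4-methylbenzene-1,2-diol | Cc1ccc(O)c(O)c1Br
A10 | alternative 3 | 2,5-dibromo-3,4-dimethoxythiophene 1,1-dioxide | COC1=C(Br)S(=O)(=O)C(Br)=C1OC
A11 | alternative 3 | 1-bromopropyne | CC#CBr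
A12 | alternative 3 | 1,2,4-tribromo-5,6-dimethoxy-3-methylbenzene | COc1c(OC)c(Br)c(Br)c(C)c1Br
A13 | alternative 3 | 3,4-dimethoxythiophene | COc1cscc1OC
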